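The runs were generated by integration with made-up constants; noise was put on by code.

Which recipe left the most mono adduct at the end, and what did each slow addition cost?

| flask | substrate | reagent | remark | time |
|---|---|---|---|---|
| north-east | 0.050 M | 0.060 M | run made earlier |  |
| north | 0.050 M | 0.030 M | run made earlier |  |
| south | 0.050 M | 0.12 M | run made earlier |  |
| south-east | 0.025 M | 0.060 M | run made earlier |  |
| grey | 0.050 M (fed, over 3.0 h) | 0.0600 M | all else is in the flask from the start; the feed brings no volume worth counting | 15 h |
| ochre | 0.050 M | 0.0600 M (fed, over 3.0 h) | all else is in the flask from the start; the feed brings no volume worth counting | 15 h |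
| violet | 0.050 M | 0.0600 M | everything together at the start | 15 h |
| green | 0.050 M | 0.0600 M (in portions, 2, over 3.0 h) | first portion at the start, last at 3.0 h | 15 h |

- the flask that comes out highest in amount of mono adduct, in percent of the substrate charged, or "all alike" when all lie within 1.5 percentage points (grey / ochre / violet / green / all alike)
- mono adduct at the end, in percent of the substrate charged, grey
- mono adduct at the end, in percent of the substrate charged, ochre
- mono adduct at the end, in percent of the substrate charged, violet
- mono adduct at the end, in percent of the substrate charged, green

- the numbers in the tables scatter by 0.5 percentage points (one standard deviation)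

| run | time / h | mono adduct / % | substrate / % |
|---|---|---|---|
| north-east | 3.00 | 40.6 | 11.4 |
| north-east | 6.00 | 38.6 | 8.7 |
| north-east | 10.0 | 39.2 | 7.5 |
| north-east | 12.0 | 39.4 | 6.9 |
| north-east | 15.0 | 39.0 | 6.1 |
| north | 1.50 | 34.0 | 32.3 |
| north | 5.00 | 35.3 | 18.3 |
| north | 8.00 | 34.5 | 15.3 |
| north | 12.0 | 34.9 | 10.6 |
| north | 20.0 | 34.6 | 7.6 |
| south | 4.00 | 16.1 | 1.2 |
| south | 8.00 | 12.3 | 0.5 |
| south | 10.0 | 12.2 | 1.0 |
| south | 15.0 | 11.6 | 0 |
| south | 20.0 | 12.4 | 1.5 |
| south-east | 4.00 | 23.0 | 2.6 |
| south-east | 8.00 | 16.1 | 0.6 |
| south-east | 10.0 | 14.7 | 1.4 |
| south-east | 15.0 | 12.3 | 0.6 |
| south-east | 20.0 | 12.9 | 0.7 |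

(standard deviation of a reading: 0.5 percentage points)

In the north run mono adduct stayed near 34.9 % while substrate fell from 10.6 % at 12.0 h to 7.6 % at 20.0 h, so something was taking substrate without making mono adduct. I took this loss to be second order in substrate and read from those two points a self-loss time, the span over which the reciprocal of the share of substrate left rises by one, which is the second-order half-life of substrate at its charge: 2.15 h. The feed of 3.0 h is longer than that. I took the adduct steps to be first order in reagent, so at given [substrate] and [mono adduct] the level of reagent does not change how it divides between them. What the feed changes is the time given to self-loss, which needs no reagent.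

For ochre I therefore set two extremes. With reagent in at once, ochre is violet, and violet repeats the north-east run, 39.0 % at 15.0 h. With reagent held back for the length of the feed, a share of 41.7 % of the substrate is left and 58.3 % is lost. Reagent then stands at 2.88 to substrate, beyond the 2.40 of the south-east run, which ended at 12.9 % of its own substrate. That figure belongs to the south-east ratio and could not be carried over, and I expected this extreme to keep a smaller share, so I let the range run from the north-east figure down to no mono adduct. The real feed takes substrate away from the start, but slowly, so I committed to the middle of that range, 19.5 %. I expected violet highest and placed green, with part of its reagent in at the start, between ochre and violet. Grey I did not reckon this way.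

The forecast said violet, with grey 31 %, ochre 12 %, violet 39.2 % and green 17 %. It too read that “Substrate also self-consumes”, but its ochre stood below my figure.

The flasks gave violet as highest: grey 33.3 %, ochre 17.8 %, violet 39.1 %, green 25.7 %.

    substrate + reagent → mono adduct + released group (k = 38.0 M⁻¹ h⁻¹)
    reagent + mono adduct → bis adduct + released group (k = 21.0 M⁻¹ h⁻¹)
    reagent + bis adduct → tris adduct + released group (k = 31.0 M⁻¹ h⁻¹)
    2 substrate → self-condensation product (k = 5.40 M⁻¹ h⁻¹)

Taking the self-condensation path away closes the gap between violet and ochre from 21 percentage points to 0 points. At the end of its feed, ochre held 40.5 % of the substrate charged as self-condensation product, under the 58.3 % reckoned from the self-loss time. Green has the same self-loss time and the same span before its last portion, but its first portion went in at the start, and just before the last addition it held 30.8 % as self-condensation product, less than ochre at the end of its feed.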